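**Retrosynthetic overview** (benzofuran numbering: O1, C2, C3, C3a, C4–C7, C7a)
1. Target 10 ⇐ 9 by ionic hydrogenation of the C2=C3 aryl enol ether; 9 ⇐ trienone 8 by conjugate reduction of C4=C5 and kinetic protonation of C5. All three hydrogens are delivered to the face opposite the angular allyl group, which gives the all-cis furan ring and the 5-methoxy group cis to allyl.
2. Key disconnection of 8: the O1–C7a and C3–C3a bonds of the furan ring, made together by a dearomative (3+2) annulation of phenol 6 with silyl enol ether 2 of an aryl ethyl ketone.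
3. Feature used: in the six-membered ring the ketone carbon C6 is para to the quaternary carbon C3a, and the enol-ether carbon C7a is the neighbour of C3a. The ring is therefore an oxidised 4-allylphenol with a leaving group on the meta carbon, and O1–C2(aryl)=C3(methyl) is the enol of the ketone.
4. Only C3a is set in the key step, by a sulfinyl group on C7a that serves as chiral director and is then expelled as the leaving group.
5. Ring order: the benzene ring of 6 is bought; it is dearomatised to the cyclohexadienone and the furan ring is closed onto it in the same step.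

Key step: step 5

Assumption: ketone 1 and phenol 3 are taken as commercial; the menthyl sulfinate is used as the enantiomer whose sulfinyl group delivers the (3aS) product in step 5.

Step 1
Reactants: 1 1-(3,4,5-trimethoxyphenyl)propan-1-one
Product: 2 (Z)-tert-butyldimethyl{[1-(3,4,5-trimethoxyphenyl)prop-1-en-1-yl]oxy}silane
Conditions: t-BuMe2SiOTf, Et3N, CH2Cl2, 0 °C to rt
Reagents that add atoms: tert-butyldimethylsilyl trifluoromethanesulfonate, CC(C)(C)[Si](C)(C)OS(=O)(=O)C(F)(F)F
Why: Soft enolisation of the aryl ethyl ketone (silyl enol ether formation) should give mainly the Z enol ether; its geometry is lost later and does not matter.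

Step 2
Reactants: 3 5-bromo-2-methoxyphenol
Product: 4 2-methoxy-5-(4-methylbenzenesulfinyl)phenol
Conditions: n-BuLi (2.1 equiv), THF, −78 °C; then menthyl 4-methylbenzenesulfinate (crystalline diastereomer, the enantiomer that leads to (3aS)-8), −78 to −40 °C; aq. NH4Cl
Reagents that add atoms: menthyl 4-methylbenzenesulfinate, CC(C)C1CCC(C)CC1OS(=O)c1ccc(C)cc1
Why: Bromine–lithium exchange on the lithium phenoxide and substitution at sulfur with inversion (Andersen sulfoxide synthesis) should give the sulfoxide as one enantiomer.

Step 3
Reactants: 4 2-methoxy-5-(4-methylbenzenesulfinyl)phenol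
Product: 5 4-iodo-2-methoxy-5-(4-methylbenzenesulfinyl)phenol
Conditions: N-iodosuccinimide, MeCN, 0 °C to rt
Reagents that add atoms: N-iodosuccinimide, O=C1CCC(=O)N1I
Why: Electrophilic aromatic iodination should go para to the free hydroxy group, the strongest director on the ring.

Step 4
Reactants: 5 4-iodo-2-methoxy-5-(4-methylbenzenesulfinyl)phenol
Product: 6 2-methoxy-5-(4-methylbenzenesulfinyl)-4-(prop-2-en-1-yl)phenol
Conditions: allylSnBu3, Pd(PPh3)4 (5 mol %), DMF, 60 °C
Reagents that add atoms: allyltributylstannane, C=CC[Sn](CCCC)(CCCC)CCCC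
Why: Stille coupling of the aryl iodide under zerovalent palladium tolerates the free phenol and the sulfoxide and, being neutral, should leave the allyl double bond out of conjugation.

Step 5
Reactants: 6 2-methoxy-5-(4-methylbenzenesulfinyl)-4-(prop-2-en-1-yl)phenol; 2 (Z)-tert-butyldimethyl{[1-(3,4,5-trimethoxyphenyl)prop-1-en-1-yl]oxy}silane
Product: 8 (3aS)-5-methoxy-3-methyl-3a-(prop-2-en-1-yl)-2-(3,4,5-trimethoxyphenyl)-1-benzofuran-6(3aH)-one, via dienone ketone 7 (not isolated)
Conditions: PhI(OAc)2, (CF3)2CHOH/CH2Cl2 (1:4), −40 °C; then DBU, 0 °C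
Reagents that add atoms: none
Why: Proposed new method: PhI(OAc)2 (trivalent iodine) oxidises phenol 6 to the phenoxonium ion, enol ether 2 attacks its para carbon (the allyl-bearing carbon, which becomes C3a) to give dienone ketone 7, and DBU then enolises the aryl ketone so that the enol oxygen adds to the sulfinyl-bearing β-carbon of the dienone (C7a) and p-toluenesulfenate is expelled. The closest known reaction types are the trivalent-iodine-mediated para-alkylation of 4-substituted phenols by allylsilanes and enol ethers in fluorinated alcohols, the acid-promoted (3+2) annulation of p-quinone monoketals with propenylbenzenes, and addition–elimination on β-sulfinyl enones. The furan ring closes by 5-exo-trig attack of oxygen followed by elimination; attack on the other β-carbon (C4) has no leaving group and is reversible. The one new stereocentre, quaternary C3a, is set in the carbon–carbon bond formation by the neighbouring sulfinyl group: with its S–O bond in the ring plane on the side of the ring C–H, the p-tolyl group is expected to cover one face of C3a so that the enol ether enters anti to it; the auxiliary is lost in the ring closure, and the stereocentre next to the ketone in 7 disappears on enolisation. The step needs attack at the para carbon and not at the methoxy-bearing ortho carbon; the hydrogen-bonding solvent, the bulk of the trisubstituted enol ether and the low temperature are relied on for this, and it is the weakest point of the route.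

Step 6
Reactants: 8 (3aS)-5-methoxy-3-methyl-3a-(prop-2-en-1-yl)-2-(3,4,5-trimethoxyphenyl)-1-benzofuran-6(3aH)-one
Product: 9 (3aS,5R)-5-methoxy-3-methyl-3a-(prop-2-en-1-yl)-2-(3,4,5-trimethoxyphenyl)-4,5-dihydro-1-benzofuran-6(3aH)-one
Conditions: LiBH(s-Bu)3, THF, −78 °C; then AcOH, −78 °C
Reagents that add atoms: none
Why: Conjugate (1,4) hydride reduction of the α-methoxy enone, the only enone without a β-oxygen, gives the lithium enolate, and kinetic protonation of C5 on the face opposite the pseudo-axial allyl group at C3a should place the methoxy group cis to allyl (5R).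

Step 7
Reactants: 9 (3aS,5R)-5-methoxy-3-methyl-3a-(prop-2-en-1-yl)-2-(3,4,5-trimethoxyphenyl)-4,5-dihydro-1-benzofuran-6(3aH)-one
Product: 10 (2R,3S,3aS,5R)-5-methoxy-3-methyl-3a-(prop-2-en-1-yl)-2-(3,4,5-trimethoxyphenyl)-3,3a,4,5-tetrahydro-1-benzofuran-6(2H)-one
Conditions: Et3SiH, CF3CO2H, CH2Cl2, −40 to 0 °C
Reagents that add atoms: none
Why: Ionic hydrogenation: protonation of the aryl enol ether at C3 gives the 2-aryl oxocarbenium ion, and hydride transfer from the silane to C2 on the face opposite both the angular allyl group and the C3 methyl group should give the all-cis 2R,3S arrangement, the terminal alkene being inert to these conditions.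

**Compound list**
1 | 1-(3,4,5-trimethoxyphenyl)propan-1-one | CCC(=O)c1cc(OC)c(OC)c(OC)c1 | starting material
2 | (Z)-tert-butyldimethyl{[1-(3,4,5-trimethoxyphenyl)prop-1-en-1-yl]oxy}silane | C/C=C(\O[Si](C)(C)C(C)(C)C)c1cc(OC)c(OC)c(OC)c1 | intermediate
3 | 5-bromo-2-methoxyphenol | COc1ccc(Br)cc1O | starting material
4 | 2-methoxy-5-(4-methylbenzenesulfinyl)phenol (one enantiomer; auxiliary stereochemistry not shown in 4–7 or in the menthyl sulfinate) | COc1ccc(S(=O)c2ccc(C)cc2)cc1O | intermediate
5 | 4-iodo-2-methoxy-5-(4-methylbenzenesulfinyl)phenol | COc1cc(I)c(S(=O)c2ccc(C)cc2)cc1O | intermediate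
6 | 2-methoxy-5-(4-methylbenzenesulfinyl)-4-(prop-2-en-1-yl)phenol | C=CCc1cc(OC)c(O)cc1S(=O)c1ccc(C)cc1 | intermediate
7 | (4S)-6-methoxy-3-(4-methylbenzenesulfinyl)-4-[1-oxo-1-(3,4,5-trimethoxyphenyl)propan-2-yl]-4-(prop-2-en-1-yl)cyclohexa-2,5-dien-1-one, both epimers at the propan-2-yl carbon | C=CC[C@@]1(C(C)C(=O)c2cc(OC)c(OC)c(OC)c2)C=C(OC)C(=O)C=C1S(=O)c1ccc(C)cc1 | intermediate
8 | (3aS)-5-methoxy-3-methyl-3a-(prop-2-en-1-yl)-2-(3,4,5-trimethoxyphenyl)-1-benzofuran-6(3aH)-one | C=CC[C@@]12C=C(OC)C(=O)C=C1OC(c1cc(OC)c(OC)c(OC)c1)=C2C | intermediate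
9 | (3aS,5R)-5-methoxy-3-methyl-3a-(prop-2-en-1-yl)-2-(3,4,5-trimethoxyphenyl)-4,5-dihydro-1-benzofuran-6(3aH)-one | C=CC[C@@]12C[C@@H](OC)C(=O)C=C1OC(c1cc(OC)c(OC)c(OC)c1)=C2C | intermediate
10 | (2R,3S,3aS,5R)-5-methoxy-3-methyl-3a-(prop-2-en-1-yl)-2-(3,4,5-trimethoxyphenyl)-3,3a,4,5-tetrahydro-1-benzofuran-6(2H)-one | C=CC[C@@]12C[C@@H](OC)C(=O)C=C1O[C@@H](c1cc(OC)c(OC)c(OC)c1)[C@H]2C | target

**Total step count:** 7. **Longest linear sequence:** 6 steps (3 → 4 → 5 → 6 → 8 → 9 → 10).

**Steps most likely to fail**

Step 5. The enol ether may add at the methoxy-bearing ortho carbon instead of the para carbon, or the sulfinyl group may give poor facial control. The fallback sets out from 2 and builds the same ring system by the acid-promoted (3+2) annulation of a p-quinone monoketal with an electron-rich alkene, a known route to 3a-allyl hydrobenzofuranones in which the ring oxygen comes from the quinone. Commercial 3,4-dimethoxyphenol is O-allylated (allyl bromide, K2CO3, acetone) to allyl 3,4-dimethoxyphenyl ether F1. Claisen rearrangement (180 °C) should give 2-allyl-4,5-dimethoxyphenol F2, and PhI(OAc)2 in methanol should give 2-allyl-4,4,5-trimethoxycyclohexa-2,5-dien-1-one F3. F3 and 2 with Me3SiOTf (cat.) in CH2Cl2 at −78 °C should give the racemic trienone F4. Preparative HPLC on a chiral phase then brings the sequence back to the route at 8.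

Step 7. Hydride may be delivered to the wrong face, the acid may ionise the benzylic C–O bond of the product, or the allyl group may migrate. The fallback sets out from 9 and replaces the ionic reduction by a hydrogen-atom-transfer hydrogenation with Mn(dpm)3, PhSiH3 and t-BuOOH in i-PrOH. A hydrogen atom should add to C3 to give the benzylic α-oxy radical at C2, which takes up the second hydrogen atom; the terminal alkene, which would give an unstabilised secondary radical, should react more slowly. No acid is present, no new compound is formed, and the fallback comes back at 10.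

Step 6. The borohydride may add to the carbonyl group instead of the enone, or protonation of the enolate may occur from the wrong face. The fallback sets out from 8: conjugate reduction with [(Ph3P)CuH]6 in the presence of t-BuMe2SiCl should give the silyl dienol ether F5, (3aS)-6-[tert-butyl(dimethyl)silyloxy]-5-methoxy-3-methyl-3a-(prop-2-en-1-yl)-2-(3,4,5-trimethoxyphenyl)-3a,4-dihydro-1-benzofuran. F5 is isolated and then cleaved with Bu4NF/AcOH at −78 °C, so that the protonation becomes a separate, tunable operation. It comes back to the route at 9.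

**Further compounds**
F1 | step 5 | allyl 3,4-dimethoxyphenyl ether | C=CCOc1ccc(OC)c(OC)c1
F2 | step 5 | 2-allyl-4,5-dimethoxyphenol | C=CCc1cc(OC)c(OC)cc1O
F3 | step 5 | 2-allyl-4,4,5-trimethoxycyclohexa-2,5-dien-1-one | C=CCC1=CC(OC)(OC)C(OC)=CC1=O
F4 | step 5 | racemic 5-methoxy-3-methyl-3a-(prop-2-en-1-yl)-2-(3,4,5-trimethoxyphenyl)-1-benzofuran-6(3aH)-one | C=CCC12C=C(OC)C(=O)C=C1OC(c1cc(OC)c(OC)c(OC)c1)=C2C
F5 | step 6 | (3aS)-6-[tert-butyl(dimethyl)silyloxy]-5-methoxy-3-methyl-3a-(prop-2-en-1-yl)-2-(3,4,5-trimethoxyphenyl)-3a,4-dihydro-1-benzofuran | C=CC[C@@]12CC(OC)=C(O[Si](C)(C)C(C)(C)C)C=C1OC(c1cc(OC)c(OC)c(OC)c1)=C2C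
F0 | step 7 | none | none
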